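**Retrosynthetic overview**

1. The ring A oxygens come last, by Woodward cis-hydroxylation of a ring A alkene (axial acetate, equatorial OH, syn to the angular CH2OAc). The cyclopropane comes from 1,3-C–H insertion of a carbene (Bamford–Stevens) in a bornan-2-one-type ketone.
2. Key disconnection: the bond between the methyl-bearing cyclopropane carbon and the CH–OAc carbon. It is closed as a transannular Mukaiyama aldol across ring B of a trans-decalin (silyl enol ether plus axial angular aldehyde).
3. Enabling feature: ring B is the six-membered ring made of the two ring-fusion carbons, the cage CH2 and the three cyclopropane carbons. In it the CH–OAc carbon is a one-carbon 1,4-bridge (quaternary fusion carbon to methyl-bearing carbon) and the cyclopropane bond is a 1,3-bond. If the cyclopropane CH next to the CH2OAc-bearing fusion carbon is carried as a ketone, the methyl-bearing carbon is its only enolizable position and becomes the nucleophile; the same carbonyl later becomes the carbene.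
4. Ring A, the fusion-carbon/CMe2 bond and the ring A alkene come from an Ireland–Claisen ring contraction of a temporary δ-lactone. Ring B comes from an organocatalytic Michael/aldol annulation and two enolate alkylations.
5. Ring order: B, then the temporary δ-lactone, then A, then the bicyclo[2.2.1] bridge (key step), then the cyclopropane.

Key step: step 12

Assumption: the (S)-diarylprolinol silyl ether is taken to give the (R)-ester 5 and (S)-Me-CBS the (R)-carbinol 13; if either sense proves opposite, the enantiomeric catalyst is used.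

**Route**

Step 1
Reactants: 1 tert-butyl 3-oxopentanoate; 2 ethyl (E)-4-oxobut-2-enoate
Product: 5 ethyl (1R)-4-methyl-3-oxocyclohex-4-ene-1-carboxylate, via Michael adduct 3 (not isolated), via cyclohexenone diester 4 (not isolated)
Conditions: (S)-2-[diphenyl(trimethylsilyloxy)methyl]pyrrolidine (10 mol%), PhCO2H (10 mol%), toluene, rt; then TsOH·H2O (20 mol%), toluene, 80 °C
Reagents that add atoms: none
Why: Iminium-catalysed asymmetric Michael addition of the β-keto ester to the enal, then acid-mediated aldol condensation and tert-butyl ester cleavage/decarboxylation (organocatalytic cyclohexenone annulation); the ester-bearing stereocenter is set in the Michael step by the shielded face of the iminium ion.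

Step 2
Reactants: 5 ethyl (1R)-4-methyl-3-oxocyclohex-4-ene-1-carboxylate
Product: 7 ethyl (1R,2R)-2-[(benzyloxy)methyl]-4-methyl-3-oxocyclohex-4-ene-1-carboxylate, via lithium dienolate 6 (not isolated)
Conditions: LiN(iPr)2, THF, −78 °C; BnOCH2Cl, −78 to −40 °C
Reagents that add atoms: benzyl chloromethyl ether, ClCOCc1ccccc1
Why: Kinetic α′-enolate alkylation of a 2-methylcyclohexenone (as in C-6 alkylation of carvone); the electrophile should enter anti to the neighbouring ester group and give the trans product.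

Step 3
Reactants: 7 ethyl (1R,2R)-2-[(benzyloxy)methyl]-4-methyl-3-oxocyclohex-4-ene-1-carboxylate
Product: 9 ethyl (1R,2S)-2-[(benzyloxy)methyl]-2-(2-tert-butoxy-2-oxoethyl)-4-methyl-3-oxocyclohex-4-ene-1-carboxylate, via lithium dienolate 8 (not isolated)
Conditions: LiN(iPr)2, THF, −78 °C; BrCH2CO2tBu, DMPU, −78 to −20 °C
Reagents that add atoms: tert-butyl bromoacetate, BrCC(=O)OC(C)(C)C
Why: Second α′-enolate alkylation, again anti to the ester, so the acetate arm should end trans and the CH2OBn group cis to CO2Et; this fixes the absolute configuration of the future CH2OAc-bearing fusion carbon, and any minor isomer is a separable diastereomer.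

Step 4
Reactants: 9 ethyl (1R,2S)-2-[(benzyloxy)methyl]-2-(2-tert-butoxy-2-oxoethyl)-4-methyl-3-oxocyclohex-4-ene-1-carboxylate
Product: 10 2-[(1S,6R)-1-[(benzyloxy)methyl]-6-(ethoxycarbonyl)-3-methyl-2-oxocyclohex-3-en-1-yl]acetic acid
Conditions: CF3CO2H, CH2Cl2, 0 °C to rt
Reagents that add atoms: none
Why: Acidolysis of the tert-butyl ester (loss of isobutene), which leaves the ethyl ester, benzyl ether and enone untouched.

Step 5
Reactants: 10 2-[(1S,6R)-1-[(benzyloxy)methyl]-6-(ethoxycarbonyl)-3-methyl-2-oxocyclohex-3-en-1-yl]acetic acid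
Product: 12 ethyl (1R,2S)-2-[(benzyloxy)methyl]-4-methyl-2-(4-methyl-2-oxopent-3-en-1-yl)-3-oxocyclohex-4-ene-1-carboxylate, via pyridyl thioester 11 (not isolated)
Conditions: 2,2'-dipyridyl disulfide, PPh3, CH2Cl2, rt; then Me2C=CHMgBr, THF, −78 °C
Reagents that add atoms: (2-methylprop-1-en-1-yl)magnesium bromide, CC(C)=C[Mg]Br
Why: Ketone synthesis from an S-(2-pyridyl) thioester and a Grignard reagent; chelation-assisted acyl transfer at −78 °C should be faster than attack on the ring enone (flanked by a quaternary carbon) or on the ethyl ester, and the product is not over-added.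

Step 6
Reactants: 12 ethyl (1R,2S)-2-[(benzyloxy)methyl]-4-methyl-2-(4-methyl-2-oxopent-3-en-1-yl)-3-oxocyclohex-4-ene-1-carboxylate
Product: 13 ethyl (1R,2S)-2-[(benzyloxy)methyl]-2-[(2R)-2-hydroxy-4-methylpent-3-en-1-yl]-4-methyl-3-oxocyclohex-4-ene-1-carboxylate
Conditions: (S)-Me-CBS oxazaborolidine (20 mol%), BH3·SMe2, THF, −40 °C; MeOH
Reagents that add atoms: none
Why: CBS reduction with the alkenyl group as the large substituent sets the (R)-allylic carbinol by reagent control; the side-chain enone should react before the ring ketone, which is flanked by a quaternary carbon.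

Step 7
Reactants: 13 ethyl (1R,2S)-2-[(benzyloxy)methyl]-2-[(2R)-2-hydroxy-4-methylpent-3-en-1-yl]-4-methyl-3-oxocyclohex-4-ene-1-carboxylate
Product: 14 (3R,4aS,8aR)-4a-[(benzyloxy)methyl]-6-methyl-3-(2-methylprop-1-en-1-yl)-3,4,4a,8a-tetrahydro-1H-isochromene-1,5(8H)-dione (trans-fused δ-lactone)
Conditions: Ti(OiPr)4 (20 mol%), toluene, 90 °C, removal of EtOH
Reagents that add atoms: none
Why: Titanium-catalysed transesterification closes the temporary δ-lactone under neutral conditions, so the allylic C–O bond does not ionize; no stereocenter is touched, and the lactone α-carbon is planarized later in any case.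

Step 8
Reactants: 14 the trans-fused δ-lactone enone
Product: 15 (3R,4aS,8aR)-4a-[(benzyloxy)methyl]-6-methyl-3-(2-methylprop-1-en-1-yl)-5-[(triethylsilyl)oxy]-3,4,4a,7,8,8a-hexahydro-1H-isochromen-1-one
Conditions: RhCl(PPh3)3 (2 mol%), Et3SiH, THF, 50 °C
Reagents that add atoms: triethylsilane, CC[SiH](CC)CC
Why: Rhodium-catalysed 1,4-hydrosilylation of the enone gives the silyl enol ether regiospecifically toward the methyl-bearing carbon; it masks the ketone during step 9 and is the nucleophile of step 12.

Step 9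
Reactants: 15 the silyl enol ether lactone
Product: 18 (4aS,8aR)-4a-[(benzyloxy)methyl]-1,1,6-trimethyl-5-[(triethylsilyl)oxy]-4,4a,7,8-tetrahydronaphthalene-8a(1H)-carboxylic acid (trans-decalin; CO2H anti to CH2OBn), via silyl ketene acetal 16 (not isolated), via trimethylsilyl ester 17 (not isolated)
Conditions: LiN(iPr)2, Me3SiCl, Et3N, THF, −78 °C to rt; toluene, 105 °C; then K2CO3, MeOH/H2O, 0 °C, work-up at pH 5
Reagents that add atoms: none
Why: Ireland–Claisen ring contraction of an alkenyl lactone: the silyl ketene acetal rearranges through a boat [3,3] transition state in which the alkenyl group, cis to CH2OBn on the lactone ring, delivers its CMe2 terminus to that face, so the quaternary–CMe2 bond, ring A with its alkene and the CO2H group anti to CH2OBn form together.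

Step 10
Reactants: 18 the trans-decalin acid
Product: 19 [(4aS,8aR)-4a-[(benzyloxy)methyl]-1,1,6-trimethyl-5-[(triethylsilyl)oxy]-4,4a,7,8-tetrahydronaphthalen-8a(1H)-yl]methanol
Conditions: LiAlH4, THF, 65 °C
Reagents that add atoms: none
Why: Hydride reduction of the hindered carboxylic acid to the neopentyl alcohol; the silyl enol ether, benzyl ether and alkene are inert.

Step 11
Reactants: 19 the neopentyl alcohol
Product: 20 (4aS,8aR)-4a-[(benzyloxy)methyl]-1,1,6-trimethyl-5-[(triethylsilyl)oxy]-4,4a,7,8-tetrahydronaphthalene-8a(1H)-carbaldehyde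
Conditions: Pr4N[RuO4] (5 mol%), N-methylmorpholine N-oxide, 4 Å sieves, CH2Cl2, rt
Reagents that add atoms: none
Why: Catalytic perruthenate oxidation of a primary alcohol under neutral conditions; the aldehyde has no α-hydrogen and the silyl enol ether should survive.

Step 12
Reactants: 20 the silyl enol ether aldehyde
Product: 22 6-[(benzyloxy)methyl]-11-hydroxy-2,2,8-trimethyltricyclo[6.2.1.0(1,6)]undec-3-en-7-one (hydroxyl syn to the CH2–CH2 bridge), via boron aldolate 21 (not isolated)
Conditions: BF3·OEt2 (1.2 equiv), CH2Cl2, −78 °C; aqueous NaHCO3, 0 °C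
Reagents that add atoms: none
Why: Proposed new method: BF3 activates the axial angular aldehyde and the β-carbon of the silyl enol ether (the methyl-bearing carbon, 1,4 across ring B) attacks it through the boat conformer of ring B, after which fluoride transfer to silicon gives Et3SiF and a chelated difluoroboron aldolate whose B–O and Si–F bonds pay for the strain of the new bicyclo[2.2.1]heptane (about 17 kcal/mol), which is why a Lewis-acid Mukaiyama aldol is chosen over a reversible base aldol. The closest known reactions are intramolecular Mukaiyama aldol closures to bridged bicyclic β-hydroxy ketones, and the closure copies the terpinyl-to-bornyl step of monoterpene biosynthesis. The bridge closes two five-membered rings at once, each 5-exo-trig at the carbonyl (enol-exo for the ring through the CH2–CH2 unit, enol-endo for the ring through the siloxy carbon), and the enol π-orbital points at the aldehyde because the formyl group is axial on the trans-decalin. The quaternary methyl-bearing stereocenter is dictated by the tether, and the carbinol center by an open transition state in which the BF3-bound oxygen lies over the CH2–CH2 bridge, away from the ring A CH2 on the neighbouring quaternary carbon and anti to the enol C–O bond, which places the hydroxyl syn to the cage CH2 as in the target. The step needs chemoselectivity for the silyl enol ether over the ring A alkene (secured by the much higher nucleophilicity of the enol ether at −78 °C) and a single enol regioisomer (secured because the other α-carbon of the masked ketone is quaternary).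

Step 13
Reactants: 22 the bridged hydroxy ketone
Product: 23 11-(benzyloxy)-6-[(benzyloxy)methyl]-2,2,8-trimethyltricyclo[6.2.1.0(1,6)]undec-3-en-7-one
Conditions: 2-benzyloxy-1-methylpyridinium triflate, MgO, PhCF3, 83 °C
Reagents that add atoms: 2-benzyloxy-1-methylpyridinium triflate, C[n+]1ccccc1OCc1ccccc1.[O-]S(=O)(=O)C(F)(F)F
Why: Neutral benzyl transfer from an oxypyridinium salt protects the strained aldol hydroxyl without forming an alkoxide, so retro-aldol opening is avoided.

Step 14
Reactants: 23 the bis-benzyl ether ketone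
Product: 24 p-toluenesulfonylhydrazone of 23
Conditions: TsNHNH2 (3 equiv), HCl (cat.), EtOH, 78 °C
Reagents that add atoms: p-toluenesulfonyl hydrazide, Cc1ccc(cc1)S(=O)(=O)NN
Why: Acid-catalysed condensation to the tosylhydrazone; the ketone is hindered in the way fenchone is, so forcing conditions are planned, and the benzyl ether blocks retro-aldol.

Step 15
Reactants: 24 the tosylhydrazone
Product: 27 11-(benzyloxy)-6-[(benzyloxy)methyl]-2,2,8-trimethyltetracyclo[6.2.1.0(1,6).0(7,9)]undec-3-ene, via sodium salt 25 (not isolated), via diazoalkane 26 (not isolated)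
Conditions: NaH (1.05 equiv), diglyme, rt, then 150 °C
Reagents that add atoms: none
Why: Aprotic Bamford–Stevens reaction: the carbene at the former carbonyl carbon has no α-hydrogen (quaternary carbon on one side, bridgehead on the other), so it should insert into the endo C–H of the CH2 across the bridgehead (as camphor tosylhydrazone gives tricyclene); the two cyclopropane CH stereocenters are fixed by the cage.

Step 16
Reactants: 27 the tetracyclic bis-benzyl ether
Product: 28 6-(hydroxymethyl)-2,2,8-trimethyltetracyclo[6.2.1.0(1,6).0(7,9)]undec-3-en-11-ol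
Conditions: Li, NH3 (l), THF, −78 °C; NH4Cl
Reagents that add atoms: none
Why: Dissolving-metal cleavage of both benzyl ethers; the isolated alkene and the unconjugated cyclopropane are not reduced.

Step 17
Reactants: 28 the diol
Product: 29 [11-acetoxy-2,2,8-trimethyltetracyclo[6.2.1.0(1,6).0(7,9)]undec-3-en-6-yl]methyl acetate
Conditions: Ac2O, pyridine, DMAP, CH2Cl2, rt
Reagents that add atoms: acetic anhydride, CC(=O)OC(C)=O
Why: Acylation of the primary and the secondary hydroxyl; no stereocenter is affected.

Step 18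
Reactants: 29 the alkene diacetate
Product: 32 6-(acetoxymethyl)-3-hydroxy-2,2,8-trimethyltetracyclo[6.2.1.0(1,6).0(7,9)]undecane-4,11-diyl diacetate (CNP0197219.1), via iodo acetate 30 (not isolated), via acetoxonium ion 31 (not isolated)
Conditions: I2, AgOAc, AcOH, rt; then H2O, 90 °C
Reagents that add atoms: silver acetate (AgOAc), CC(=O)[O-].[Ag+]; water, O
Why: Woodward cis-hydroxylation: the iodonium ion should form on the face anti to the axial CH2OAc and axial methyl, acetate opens it trans-diaxially at the carbon remote from CMe2, the acetate displaces iodide to give a cis acetoxonium ion on the hindered face, and its hydrolysis gives the axial acetate and equatorial hydroxyl found in the target.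

**Compound list**

1 | tert-butyl 3-oxopentanoate | CCC(=O)CC(=O)OC(C)(C)C | starting material
2 | ethyl (E)-4-oxobut-2-enoate | CCOC(=O)/C=C/C=O | starting material
3 | 1-tert-butyl 4-ethyl (3R)-3-(2-oxoethyl)-2-propanoylbutanedioate (C-2 epimers) | CCC(=O)C(C(=O)OC(C)(C)C)[C@@H](CC=O)C(=O)OCC | intermediate
4 | 2-tert-butyl 1-ethyl (1R)-4-methyl-3-oxocyclohex-4-ene-1,2-dicarboxylate (C-2 epimers) | CCOC(=O)[C@H]1C(C(=O)OC(C)(C)C)C(=O)C(C)=CC1 | intermediate
5 | ethyl (1R)-4-methyl-3-oxocyclohex-4-ene-1-carboxylate | CCOC(=O)[C@H]1CC(=O)C(C)=CC1 | intermediate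
6 | lithium dienolate of 5 (enolized toward C-2) | CCOC(=O)[C@H]1C=C(O[Li])C(C)=CC1 | intermediate
7 | ethyl (1R,2R)-2-[(benzyloxy)methyl]-4-methyl-3-oxocyclohex-4-ene-1-carboxylate | c1ccccc1COC[C@@H]1C(=O)C(C)=CC[C@H]1C(=O)OCC | intermediate
8 | lithium dienolate of 7 | c1ccccc1COCC1=C(O[Li])C(C)=CC[C@H]1C(=O)OCC | intermediate
9 | ethyl (1R,2S)-2-[(benzyloxy)methyl]-2-(2-tert-butoxy-2-oxoethyl)-4-methyl-3-oxocyclohex-4-ene-1-carboxylate | c1ccccc1COC[C@@]1(CC(=O)OC(C)(C)C)C(=O)C(C)=CC[C@H]1C(=O)OCC | intermediate
10 | 2-[(1S,6R)-1-[(benzyloxy)methyl]-6-(ethoxycarbonyl)-3-methyl-2-oxocyclohex-3-en-1-yl]acetic acid | c1ccccc1COC[C@@]1(CC(=O)O)C(=O)C(C)=CC[C@H]1C(=O)OCC | intermediate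
11 | S-(pyridin-2-yl) thioester of 10 | c1ccccc1COC[C@@]1(CC(=O)Sc2ccccn2)C(=O)C(C)=CC[C@H]1C(=O)OCC | intermediate
12 | ethyl (1R,2S)-2-[(benzyloxy)methyl]-4-methyl-2-(4-methyl-2-oxopent-3-en-1-yl)-3-oxocyclohex-4-ene-1-carboxylate | c1ccccc1COC[C@@]1(CC(=O)C=C(C)C)C(=O)C(C)=CC[C@H]1C(=O)OCC | intermediate
13 | ethyl (1R,2S)-2-[(benzyloxy)methyl]-2-[(2R)-2-hydroxy-4-methylpent-3-en-1-yl]-4-methyl-3-oxocyclohex-4-ene-1-carboxylate | c1ccccc1COC[C@@]1(C[C@@H](O)C=C(C)C)C(=O)C(C)=CC[C@H]1C(=O)OCC | intermediate
14 | (3R,4aS,8aR)-4a-[(benzyloxy)methyl]-6-methyl-3-(2-methylprop-1-en-1-yl)-3,4,4a,8a-tetrahydro-1H-isochromene-1,5(8H)-dione | c1ccccc1COC[C@]12C[C@H](C=C(C)C)OC(=O)[C@@H]1CC=C(C)C2=O | intermediate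
15 | (3R,4aS,8aR)-4a-[(benzyloxy)methyl]-6-methyl-3-(2-methylprop-1-en-1-yl)-5-[(triethylsilyl)oxy]-3,4,4a,7,8,8a-hexahydro-1H-isochromen-1-one | c1ccccc1COC[C@]12C[C@H](C=C(C)C)OC(=O)[C@@H]1CCC(C)=C2O[Si](CC)(CC)CC | intermediate
16 | trimethylsilyl ketene acetal of lactone 15 | c1ccccc1COC[C@]12C[C@H](C=C(C)C)OC(O[Si](C)(C)C)=C1CCC(C)=C2O[Si](CC)(CC)CC | intermediate
17 | trimethylsilyl ester of acid 18 | c1ccccc1COC[C@]12CC=CC(C)(C)[C@]1(C(=O)O[Si](C)(C)C)CCC(C)=C2O[Si](CC)(CC)CC | intermediate
18 | (4aS,8aR)-4a-[(benzyloxy)methyl]-1,1,6-trimethyl-5-[(triethylsilyl)oxy]-4,4a,7,8-tetrahydronaphthalene-8a(1H)-carboxylic acid | c1ccccc1COC[C@]12CC=CC(C)(C)[C@]1(C(=O)O)CCC(C)=C2O[Si](CC)(CC)CC | intermediate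
19 | [(4aS,8aR)-4a-[(benzyloxy)methyl]-1,1,6-trimethyl-5-[(triethylsilyl)oxy]-4,4a,7,8-tetrahydronaphthalen-8a(1H)-yl]methanol | c1ccccc1COC[C@]12CC=CC(C)(C)[C@]1(CO)CCC(C)=C2O[Si](CC)(CC)CC | intermediate
20 | (4aS,8aR)-4a-[(benzyloxy)methyl]-1,1,6-trimethyl-5-[(triethylsilyl)oxy]-4,4a,7,8-tetrahydronaphthalene-8a(1H)-carbaldehyde | c1ccccc1COC[C@]12CC=CC(C)(C)[C@]1(C=O)CCC(C)=C2O[Si](CC)(CC)CC | intermediate
21 | O-difluoroboryl aldolate of 22 | c1ccccc1COC[C@]12CC=CC(C)(C)[C@]13CC[C@](C)(C2=O)[C@H]3OB(F)F | intermediate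
22 | 6-[(benzyloxy)methyl]-11-hydroxy-2,2,8-trimethyltricyclo[6.2.1.0(1,6)]undec-3-en-7-one (hydroxyl syn to the CH2–CH2 bridge) | c1ccccc1COC[C@]12CC=CC(C)(C)[C@]13CC[C@](C)(C2=O)[C@H]3O | intermediate
23 | 11-(benzyloxy)-6-[(benzyloxy)methyl]-2,2,8-trimethyltricyclo[6.2.1.0(1,6)]undec-3-en-7-one | c1ccccc1COC[C@]12CC=CC(C)(C)[C@]13CC[C@](C)(C2=O)[C@H]3OCc1ccccc1 | intermediate
24 | p-toluenesulfonylhydrazone of 23 (C=N geometry not defined) | c1ccccc1COC[C@]12CC=CC(C)(C)[C@]13CC[C@](C)(C2=NNS(=O)(=O)c2ccc(C)cc2)[C@H]3OCc1ccccc1 | intermediate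
25 | sodium salt of 24 | c1ccccc1COC[C@]12CC=CC(C)(C)[C@]13CC[C@](C)(C2=N[N-]S(=O)(=O)c2ccc(C)cc2)[C@H]3OCc1ccccc1.[Na+] | intermediate
26 | 7-diazo analogue of 23 | c1ccccc1COC[C@]12CC=CC(C)(C)[C@]13CC[C@](C)(C2=[N+]=[N-])[C@H]3OCc1ccccc1 | intermediate
27 | 11-(benzyloxy)-6-[(benzyloxy)methyl]-2,2,8-trimethyltetracyclo[6.2.1.0(1,6).0(7,9)]undec-3-ene | c1ccccc1COC[C@]12CC=CC(C)(C)[C@]13C[C@@H]1[C@H]2[C@]1(C)[C@H]3OCc1ccccc1 | intermediate
28 | 6-(hydroxymethyl)-2,2,8-trimethyltetracyclo[6.2.1.0(1,6).0(7,9)]undec-3-en-11-ol | OC[C@]12CC=CC(C)(C)[C@]13C[C@@H]1[C@H]2[C@]1(C)[C@H]3O | intermediate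
29 | [11-acetoxy-2,2,8-trimethyltetracyclo[6.2.1.0(1,6).0(7,9)]undec-3-en-6-yl]methyl acetate | CC(=O)OC[C@]12CC=CC(C)(C)[C@]13C[C@@H]1[C@H]2[C@]1(C)[C@H]3OC(C)=O | intermediate
30 | 4-acetoxy-3-iodo triacetate (acetate and iodide trans-diaxial) | CC(=O)OC[C@]12C[C@H](OC(C)=O)[C@@H](I)C(C)(C)[C@]13C[C@@H]1[C@H]2[C@]1(C)[C@H]3OC(C)=O | intermediate
31 | cis-3,4-acetoxonium (2-methyl-1,3-dioxolan-2-ylium) acetate | CC(=O)OC[C@]12C[C@H](O[C+](C)O4)[C@H]4C(C)(C)[C@]13C[C@@H]1[C@H]2[C@]1(C)[C@H]3OC(C)=O.CC(=O)[O-] | intermediate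
32 | 6-(acetoxymethyl)-3-hydroxy-2,2,8-trimethyltetracyclo[6.2.1.0(1,6).0(7,9)]undecane-4,11-diyl diacetate (CNP0197219.1) | CC(=O)OC[C@]12C[C@H](OC(C)=O)[C@H](O)C(C)(C)[C@]13C[C@@H]1[C@H]2[C@]1(C)[C@H]3OC(C)=O | target

**Step count and risks**

Total step count: 18. Longest linear sequence: 18 steps (from 1 and 2).

Steps most likely to fail:

1. Step 12 (proposed new method). The bridging aldol may stall or revert because of the strain of the new bicyclo[2.2.1]heptane, the enol ether may be protodesilylated, or the ring A alkene may attack the activated aldehyde. The fallback uses known chemistry and sets out from 20. Bromination of the silyl enol ether with N-bromosuccinimide (THF, −78 °C) should give the α-bromo ketone aldehyde F1. SmI2 (THF, −78 °C) should then generate the samarium enolate regiospecifically, and an intramolecular samarium Reformatsky-type aldol onto the aldehyde, held as a trivalent samarium aldolate chelate, should give the same β-hydroxy ketone. The fallback comes back to the route at 22.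

2. Step 9. Enolization of the hindered lactone may be incomplete, or the boat transition state that joins two fully substituted carbons may be too congested, so that the ketene acetal decomposes instead of rearranging. The fallback sets out from 7 and builds ring A by an acyclic Ireland–Claisen rearrangement and metathesis. Alkylation of the lithium enolate of 7 with allyl bromide should give the allyl ketone F2, and LiOH should hydrolyse it to the acid F3. Prenyl bromide with K2CO3 in DMF should give the prenyl ester F4, and 1,4-hydrosilylation with [CuH(PPh3)]6 (cat.) and Et3SiH (which spares the terminal alkene) should give the silyl enol ether F5. Ireland–Claisen rearrangement (LiN(iPr)2, Me3SiCl, THF, −78 °C to 60 °C) should add the prenyl terminus anti to the allyl group and give the acid F6, with any diastereomer separated here. Ring-closing metathesis with the second-generation Grubbs catalyst closes ring A, and the fallback comes back to the route at 18.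

3. Step 18. The iodonium ion may form on, or be opened from, the other face, acetate may open it at the other carbon, or the acetyl group may migrate to the equatorial hydroxyl. The fallback sets out from 28. Hydrogen-bond-directed dihydroxylation with OsO4·TMEDA (CH2Cl2, −78 °C; then aqueous Na2SO3), directed by the axial CH2OH, should give the tetraol F7 with the diol syn to that group. Trimethyl orthoacetate with camphorsulfonic acid, followed by Ac2O and pyridine, should give the cyclic orthoester diacetate F8. Hydrolysis of the orthoester in aqueous AcOH should open it to the axial acetate and equatorial alcohol, and the fallback comes back to the route at 32.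

Further compounds
F1 | step 12 | (4aS,8aR)-4a-[(benzyloxy)methyl]-6-bromo-1,1,6-trimethyl-5-oxo-4,4a,5,6,7,8-hexahydronaphthalene-8a(1H)-carbaldehyde (either C-6 epimer) | c1ccccc1COC[C@]12CC=CC(C)(C)[C@]1(C=O)CCC(C)(Br)C2=O
F2 | step 9 | ethyl (1R,2S)-2-allyl-2-[(benzyloxy)methyl]-4-methyl-3-oxocyclohex-4-ene-1-carboxylate | c1ccccc1COC[C@@]1(CC=C)C(=O)C(C)=CC[C@H]1C(=O)OCC
F3 | step 9 | (1R,2S)-2-allyl-2-[(benzyloxy)methyl]-4-methyl-3-oxocyclohex-4-ene-1-carboxylic acid | c1ccccc1COC[C@@]1(CC=C)C(=O)C(C)=CC[C@H]1C(=O)O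
F4 | step 9 | 3-methylbut-2-en-1-yl (1R,2S)-2-allyl-2-[(benzyloxy)methyl]-4-methyl-3-oxocyclohex-4-ene-1-carboxylate | c1ccccc1COC[C@@]1(CC=C)C(=O)C(C)=CC[C@H]1C(=O)OCC=C(C)C
F5 | step 9 | triethylsilyl enol ether of F4 | c1ccccc1COC[C@@]1(CC=C)C(O[Si](CC)(CC)CC)=C(C)CC[C@H]1C(=O)OCC=C(C)C
F6 | step 9 | 2-allyl-2-[(benzyloxy)methyl]-4-methyl-1-(2-methylbut-3-en-2-yl)-3-[(triethylsilyl)oxy]cyclohex-3-ene-1-carboxylic acid (CO2H anti to CH2OBn) | c1ccccc1COC[C@@]1(CC=C)C(O[Si](CC)(CC)CC)=C(C)CC[C@@]1(C(=O)O)C(C)(C)C=C
F7 | step 18 | 6-(hydroxymethyl)-2,2,8-trimethyltetracyclo[6.2.1.0(1,6).0(7,9)]undecane-3,4,11-triol (3,4-diol syn to CH2OH) | OC[C@]12C[C@H](O)[C@H](O)C(C)(C)[C@]13C[C@@H]1[C@H]2[C@]1(C)[C@H]3O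
F8 | step 18 | 3,4-O-(1-methoxyethylidene) orthoester of F7 as the 6-CH2 and 11-O diacetate (orthoester carbon epimers) | CC(=O)OC[C@]12C[C@H](OC(C)(OC)O4)[C@H]4C(C)(C)[C@]13C[C@@H]1[C@H]2[C@]1(C)[C@H]3OC(C)=O
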